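Everything rests on opening the furan ring at two bonds, chromone C3–C1' and chromone C2–O(C2'). The feature exploited is on ring B: the furan oxygen on C2' lies para to the free C5' hydroxyl and ortho to the C1'–C3 bond, the imprint of a p-quinone that accepted a carbon nucleophile. In one operation, the nucleophilic C3 of 2-(dimethylamino)chromone 9 adds to C6 of 2,2-dimethylchroman-5,8-dione 15 and the resulting hydroquinone oxygen expels dimethylamine from C2, which closes the furan and delivers ring B fully oxygenated. Precursor 9 already carries the C5–C6 fused dimethylchroman, the 8-prenyl group and a 7-O-allyl ether that is later removed without acid.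

Key step: step 10

Assumption: the target is achiral, so no stereocentre has to be set; locants follow chromone numbering (O1, C2–C4, C4a, C5–C8, C8a) with C1'–C6' for ring B (C1' on C3, furan oxygen on C2'), chroman numbering is used for the quinone fragment, and "prenyl" means 3-methylbut-2-en-1-yl.

Step 1
Reactants: 1 phloroacetophenone (2',4',6'-trihydroxyacetophenone); 2 prenyl bromide
Product: 3 diprenylphloroacetophenone (1-[2,4,6-trihydroxy-3,5-bis(3-methylbut-2-en-1-yl)phenyl]ethan-1-one)
Conditions: 2 (2.1 equiv), 10% aq. KOH, 0 °C → rt; then dil. HCl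
Reagents that add atoms: none
Why: Phenoxide C-alkylation of the phloroglucinol-type anion in water, where solvation of oxygen steers the ambident anion to carbon, should place a prenyl group on each of the two free ring positions.

Step 2
Reactants: 3 diprenylphloroacetophenone
Product: 4 allyl ether (1-[4-(allyloxy)-2,6-dihydroxy-3,5-bis(3-methylbut-2-en-1-yl)phenyl]ethan-1-one)
Conditions: allyl bromide (1.05 equiv), K2CO3 (1.1 equiv), acetone, rt
Reagents that add atoms: allyl bromide, C=CCBr
Why: Williamson etherification with one equivalent of halide and a weak base should take the 4-hydroxyl, which is the most acidic (para to the acetyl group) and the only one not hydrogen-bonded to the ketone.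

Step 3
Reactants: 4 allyl ether
Product: 6 thione (7-(allyloxy)-4,5-dihydroxy-6,8-diprenyl-2H-chromene-2-thione), via β-keto dithioacid 5 (not isolated)
Conditions: CS2 (3 equiv), KOtBu (4.5 equiv), THF, 0 °C → rt; cold 1 M HCl
Reagents that add atoms: carbon disulfide, S=C=S
Why: Dithiocarboxylation of the methyl ketone enolate followed by attack of an ortho-phenoxide on the dithiocarboxylate with loss of hydrosulfide (the standard entry to 4-hydroxy-2H-chromene-2-thiones) should close the pyranone, and because the two ortho-hydroxyls are equivalent by symmetry only one product can form.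

Step 4
Reactants: 6 thione
Product: 7 methylsulfanylchromone (7-(allyloxy)-5-hydroxy-2-(methylsulfanyl)-6,8-diprenyl-4H-chromen-4-one)
Conditions: MeI (1.05 equiv), K2CO3 (1.2 equiv), acetone, rt
Reagents that add atoms: iodomethane, CI
Why: S-alkylation of the soft thioxo-enolate should give the 2-(methylsulfanyl)chromone tautomer, while the 5-hydroxyl stays free because it is hydrogen-bonded to the C4 carbonyl and only one equivalent of MeI is offered.

Step 5
Reactants: 7 methylsulfanylchromone
Product: 8 chroman-fused methylsulfanylchromone (7-(allyloxy)-2-(methylsulfanyl)-8-prenyl-4H-chromen-4-one whose O5 and C6 are bridged by C(CH3)2-CH2-CH2, i.e. a 2,2-dimethyl-3,4-dihydro-2H-pyran fused at C5-C6 with its oxygen on C5)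
Conditions: pTsOH·H2O (0.2 equiv), toluene, 70 °C
Reagents that add atoms: none
Why: Acid-catalysed Markovnikov hydroalkoxylation (cycloisomerisation of an ortho-prenylphenol) should add the 5-hydroxyl, now the only free hydroxyl, to the tertiary carbon of the neighbouring 6-prenyl group in a six-membered closure, whereas the 8-prenyl group has only ether oxygens beside it and can at most protonate reversibly.

Step 6
Reactants: 8 chroman-fused methylsulfanylchromone
Product: 9 aminochromone (7-(allyloxy)-2-(dimethylamino)-8-prenyl-4H-chromen-4-one with the same C5-C6 fused 2,2-dimethyldihydropyran, oxygen on C5)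
Conditions: Me2NH (2 M in THF, 10 equiv), DMSO, sealed tube, 100 °C
Reagents that add atoms: dimethylamine, CNC
Why: Addition–elimination of a secondary amine at C2 of a 2-alkylthiochromone (a vinylogous thioester), the usual route to 2-aminochromones, should replace methanethiolate by dimethylamine, and closing the chroman beforehand avoids a deactivating 5-phenoxide.

Step 7
Reactants: 10 2,5-dimethoxyphenol; 11 prenal (3-methylbut-2-enal)
Product: 13 chromene (5,8-dimethoxy-2,2-dimethyl-2H-chromene), via ortho-quinone methide 12 (not isolated)
Conditions: PhB(OH)2 (1.0 equiv), AcOH (cat.), toluene, reflux, Dean–Stark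
Reagents that add atoms: none
Why: Phenylboronic acid-mediated ortho-specific condensation of a phenol with an enal should generate the ortho-quinone methide at C6, the only free ortho position, which closes by oxa-6π electrocyclisation to the 2H-chromene.

Step 8
Reactants: 13 chromene
Product: 14 dimethoxychroman (5,8-dimethoxy-2,2-dimethylchroman)
Conditions: H2 (1 atm), Pd/C (10 wt%), EtOAc, rt
Reagents that add atoms: none
Why: Catalytic hydrogenation of the styrene-type C3=C4 bond should give the chroman without touching the aryl ethers.

Step 9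
Reactants: 14 dimethoxychroman
Product: 15 chromanquinone (2,2-dimethylchroman-5,8-dione)
Conditions: (NH4)2Ce(NO3)6 (2.5 equiv), MeCN/H2O, 0 °C
Reagents that add atoms: water, O
Why: Oxidative demethylation of a para-dimethoxyarene by tetravalent cerium should give the p-quinone, the two para methoxy groups leaving as methanol while the chroman oxygen remains as the alkoxy substituent of the quinone.

Step 10
Reactants: 9 aminochromone; 15 chromanquinone
Product: 17 allyl-protected coumaronochromone (7-O-allyl ether of the target with the 5'-hydroxyl free), via hydroquinone adduct 16 (not isolated)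
Conditions: AcOH, N2, rt → 60 °C; 15 (1.1 equiv) added slowly
Reagents that add atoms: none
Why: Proposed new method: in acetic acid the push–pull C3 of 9 (the position at which 2-aminochromones undergo electrophilic substitution) should add in Michael fashion to C6 of quinone 15, and tautomerisation then gives hydroquinone 16. The C5 hydroxyl of 16, ortho to the new C3–C1' bond, attacks C2 of the O-protonated aminochromone, which reacts as an exocyclic iminium, so the furan closes 5-exo-trig by addition–elimination with loss of dimethylamine and gain of aromaticity. The closest known reaction is the Nenitzescu-type synthesis of 3-acyl-5-hydroxybenzofurans from tertiary enaminones and 1,4-benzoquinones; here the enaminone is cyclic and its amino carbon also carries the ring oxygen. Regioselectivity on the quinone is required and is secured by its ring oxygen, which turns the C5 carbonyl into a vinylogous ester, so the C8 carbonyl is the stronger acceptor and its β-carbon C6 is attacked, as 2-alkoxyquinones do in Nenitzescu reactions. Within 16, C2 should win over the C4 carbonyl because it is the amidinium-type carbon bearing the protonatable leaving group, the tertiary amine excludes indole formation, and near-equimolar quinone limits oxidation of 16 to an arylquinone that cannot cyclise. No stereocentre is formed.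

Step 11
Reactants: 17 allyl-protected coumaronochromone
Product: 18 target CNP0081329.0
Conditions: Pd(PPh3)4 (5 mol%), morpholine (5 equiv), THF, rt
Reagents that add atoms: none
Why: Palladium-catalysed allyl transfer (Tsuji–Trost-type deallylation) from the aryl allyl ether to morpholine through a π-allyl complex should free the 7-hydroxyl under neutral conditions, so the ortho-prenylphenol never meets acid that could close a second chroman.

Compound list
1 | 2',4',6'-trihydroxyacetophenone | CC(=O)c1c(O)cc(O)cc1O | starting material
2 | prenyl bromide (1-bromo-3-methylbut-2-ene) | CC(C)=CCBr | starting material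
3 | 1-[2,4,6-trihydroxy-3,5-bis(3-methylbut-2-en-1-yl)phenyl]ethan-1-one | CC(=O)c1c(O)c(CC=C(C)C)c(O)c(CC=C(C)C)c1O | intermediate
4 | 1-[4-(allyloxy)-2,6-dihydroxy-3,5-bis(3-methylbut-2-en-1-yl)phenyl]ethan-1-one | CC(=O)c1c(O)c(CC=C(C)C)c(OCC=C)c(CC=C(C)C)c1O | intermediate
5 | 3-[4-(allyloxy)-2,6-dihydroxy-3,5-diprenylphenyl]-3-oxopropanedithioic acid (β-keto dithioacid, not isolated) | SC(=S)CC(=O)c1c(O)c(CC=C(C)C)c(OCC=C)c(CC=C(C)C)c1O | intermediate
6 | 7-(allyloxy)-4,5-dihydroxy-6,8-diprenyl-2H-chromene-2-thione | S=c1cc(O)c2c(O)c(CC=C(C)C)c(OCC=C)c(CC=C(C)C)c2o1 | intermediate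
7 | 7-(allyloxy)-5-hydroxy-2-(methylsulfanyl)-6,8-diprenyl-4H-chromen-4-one | CSc1cc(=O)c2c(O)c(CC=C(C)C)c(OCC=C)c(CC=C(C)C)c2o1 | intermediate
8 | 7-(allyloxy)-2-(methylsulfanyl)-8-prenyl-4H-chromen-4-one with a 2,2-dimethyl-3,4-dihydro-2H-pyran fused at C5-C6 (oxygen on C5) | CC(C)=CCc1c(OCC=C)c2CCC(C)(C)Oc2c2c1oc(SC)cc2=O | intermediate
9 | 7-(allyloxy)-2-(dimethylamino)-8-prenyl-4H-chromen-4-one with a 2,2-dimethyl-3,4-dihydro-2H-pyran fused at C5-C6 (oxygen on C5) | CC(C)=CCc1c(OCC=C)c2CCC(C)(C)Oc2c2c1oc(N(C)C)cc2=O | intermediate
10 | 2,5-dimethoxyphenol | COc1ccc(OC)c(O)c1 | starting material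
11 | 3-methylbut-2-enal (prenal) | CC(C)=CC=O | starting material
12 | 2,5-dimethoxy-6-(3-methylbut-2-en-1-ylidene)cyclohexa-2,4-dien-1-one (ortho-quinone methide, not isolated) | O=C1C(OC)=CC=C(OC)C1=CC=C(C)C | intermediate
13 | 5,8-dimethoxy-2,2-dimethyl-2H-chromene | COc1ccc(OC)c2c1C=CC(C)(C)O2 | intermediate
14 | 5,8-dimethoxy-2,2-dimethylchroman | COc1ccc(OC)c2c1CCC(C)(C)O2 | intermediate
15 | 2,2-dimethylchroman-5,8-dione | CC1(C)CCC2=C(O1)C(=O)C=CC2=O | intermediate
16 | 3-(5,8-dihydroxy-2,2-dimethylchroman-6-yl) derivative of 9 (hydroquinone adduct, not isolated) | CC(C)=CCc1c(OCC=C)c2CCC(C)(C)Oc2c2c1oc(N(C)C)c(-c1cc(O)c3OC(C)(C)CCc3c1O)c2=O | intermediate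
17 | 7-O-allyl ether of the target (benzofuro[2,3-b]chromen-4-one formed by joining C3 of 9 to chroman C6 and C2 to the chroman C5 oxygen; 5'-OH free) | CC(C)=CCc1c(OCC=C)c2CCC(C)(C)Oc2c2c1oc1oc3c4CCC(C)(C)Oc4c(O)cc3c1c2=O | intermediate
18 | CNP0081329.0: 7,5'-dihydroxy-8-prenyl coumaronochromone with 2,2-dimethyldihydropyran rings fused at C5-C6 (O on C5) and at C3'-C4' (O on C4') | CC(C)=CCc1c(O)c2c(c3c(=O)c4c(oc13)oc1c3c(c(O)cc14)OC(C)(C)CC3)OC(C)(C)CC2 | target

Total step count: 11. Longest linear sequence: 8 steps (steps 1–6, 10 and 11); steps 7–9 make the quinone in parallel.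

Steps most likely to fail

1. Step 10 (Proposed new method). The quinone may be attacked at C7 instead of C6. Adduct 16 may be oxidised by unreacted quinone before it cyclises. The hydroquinone oxygen may close onto the C4 carbonyl with loss of water, or the pyranone may open at O1 instead of losing the amine. The fallback sets out from 8 and 14 and returns at 17; it makes the C3–C1' bond by cross-coupling and closes the furan under base, where only C2 carries a leaving group. NIS in MeCN at 0 °C should iodinate the push–pull C3 position of 8 to give 3-iodo-2-(methylsulfanyl)chromone F1. NBS in MeCN should brominate 14 at C6 (para to the ring oxygen, ortho to the 5-methoxy group) to give 6-bromo-5,8-dimethoxy-2,2-dimethylchroman F2. Miyaura borylation (B2pin2, Pd(dppf)Cl2, KOAc, dioxane, 90 °C) should convert it into pinacol boronate F3. Suzuki–Miyaura coupling of F1 with F3 (Pd(dppf)Cl2, K3PO4, dioxane/H2O, 80 °C) should give 3-aryl-2-(methylsulfanyl)chromone F4. (NH4)2Ce(NO3)6 in MeCN/H2O at 0 °C should unmask arylquinone F5, and Na2S2O4 should reduce it to hydroquinone F6. On warming with K2CO3 in DMF under N2, the C5 phenoxide of F6 should displace methanethiolate from C2 by intramolecular addition–elimination, a known closure of 2'-hydroxy-2-alkylthioisoflavones to benzofuro[2,3-b]chromones, giving 17.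

2. Step 5. The acid may also ionise the 8-prenyl group, leading to double-bond migration or capture of the cation by the neighbouring allyl ether oxygen with loss of the allyl group, before the 6-prenyl closure is complete. The fallback sets out from 7 and returns at 8; it replaces proton activation by a selenium electrophile that is consumed only where an internal nucleophile is at hand. N-(phenylselanyl)phthalimide with catalytic camphorsulfonic acid in dry CH2Cl2 at 0 °C should effect phenylselenoetherification of the 6-prenyl group by the 5-hydroxyl, giving racemic 3-(phenylselanyl)chroman F7. Radical deselenation (Bu3SnH, AIBN, toluene, 80 °C) should then give 8.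

3. Step 6. The thermal displacement may stall because the electron-rich chromone is a weak acceptor, and prolonged heating with amine may open the pyranone. The fallback sets out from 8 and returns at 9; it activates the leaving group by oxidation. (NH4)6Mo7O24·4H2O (cat.) with 30% H2O2 in EtOH at 0 °C → rt, conditions that oxidise sulfur in preference to trisubstituted alkenes, should give 2-(methylsulfonyl)chromone F8. Me2NH in THF at 0 °C → rt should then displace methanesulfinate to give 9.

Further compounds
F1 | step 10 | 7-(allyloxy)-3-iodo-2-(methylsulfanyl)-8-prenyl-4H-chromen-4-one with the C5-C6 fused 2,2-dimethyldihydropyran | CC(C)=CCc1c(OCC=C)c2CCC(C)(C)Oc2c2c1oc(SC)c(I)c2=O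
F2 | step 10 | 6-bromo-5,8-dimethoxy-2,2-dimethylchroman | COc1cc(Br)c(OC)c2c1OC(C)(C)CC2
F3 | step 10 | 2-(5,8-dimethoxy-2,2-dimethylchroman-6-yl)-4,4,5,5-tetramethyl-1,3,2-dioxaborolane | COc1cc(B2OC(C)(C)C(C)(C)O2)c(OC)c2c1OC(C)(C)CC2
F4 | step 10 | 3-(5,8-dimethoxy-2,2-dimethylchroman-6-yl) derivative of 8 | CC(C)=CCc1c(OCC=C)c2CCC(C)(C)Oc2c2c1oc(SC)c(-c1cc(OC)c3OC(C)(C)CCc3c1OC)c2=O
F5 | step 10 | 3-(2,2-dimethyl-5,8-dioxochroman-6-yl) derivative of 8 (arylquinone) | CC(C)=CCc1c(OCC=C)c2CCC(C)(C)Oc2c2c1oc(SC)c(C1=CC(=O)C3=C(CCC(C)(C)O3)C1=O)c2=O
F6 | step 10 | 3-(5,8-dihydroxy-2,2-dimethylchroman-6-yl) derivative of 8 (hydroquinone) | CC(C)=CCc1c(OCC=C)c2CCC(C)(C)Oc2c2c1oc(SC)c(-c1cc(O)c3OC(C)(C)CCc3c1O)c2=O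
F7 | step 5 | racemic 3-(phenylselanyl) derivative of 8 (selenium on C3 of the C5-C6 fused dihydropyran) | CC(C)=CCc1c(OCC=C)c2CC([Se]c3ccccc3)C(C)(C)Oc2c2c1oc(SC)cc2=O
F8 | step 6 | 2-(methylsulfonyl) analogue of 8 | CC(C)=CCc1c(OCC=C)c2CCC(C)(C)Oc2c2c1oc(S(C)(=O)=O)cc2=O
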